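**Assumptions:** the target is the enantiomer encoded in the SMILES, which I assign as 6R,7R,8S,10R (germacrane numbering, used throughout). Catalysts, ligands and simple reagents are bought and not numbered. The route has not been run; the steps that carry the most risk are listed at the end.

## Retrosynthetic overview

1. The ten-membered carbocycle is closed last by ring-closing metathesis at the Z-C4=C5 alkene.
2. The C7–C8 bond, the α-methylene lactone and the C7/C8 stereocentres come from a Zn-Barbier union of a furanone aldehyde with a 3-(bromomethyl)butenolide; the C8-OH is then angeloylated.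
3. Key step: a Pd-catalysed enantioselective allylation at C2 of an aromatic 3-silyloxyfuran breaks the furan aromaticity and creates the 3(2H)-furanone and the C10 quaternary centre in one operation.
4. The silyloxyfuran comes from 2-acetyl-5-methylfuran, which supplies C14, C10, C1–C4, C15 and the ring oxygen. The butenolide (C6 stereocentre) comes from asymmetric alkynylation of crotonaldehyde.
5. Ring order: furan → furanone; butenolide → α-methylene-γ-lactone (Barbier) → macrocycle (RCM).

## Route

**Step 1**
Reactants: 1, 2-acetyl-5-methylfuran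
Product: 2, 1-(4-bromo-5-methylfuran-2-yl)ethan-1-one
Conditions: Br2 (1.05 eq), AlCl3 (2.5 eq), ClCH2CH2Cl, 0 °C → rt
Reagents that add atoms: bromine, BrBr
Why: Electrophilic aromatic bromination under "swamping-catalyst" conditions, where the AlCl3-complexed acetyl group suppresses side-chain bromination and directs Br+ to the only activated free ring position, the β-carbon next to the methyl group.

**Step 2**
Reactants: 2, 1-(4-bromo-5-methylfuran-2-yl)ethan-1-one
Product: 3, 3-bromo-2-methyl-5-(prop-1-en-2-yl)furan
Conditions: Ph3PCH3Br, KOtBu, THF, 0 °C → rt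
Reagents that add atoms: methyltriphenylphosphonium bromide, C[P+](c1ccccc1)(c1ccccc1)c1ccccc1.[Br-]
Why: Wittig methylenation of an aryl methyl ketone with a non-stabilised ylide installs the isopropenyl group (future C4/C15) and leaves the aryl bromide untouched.

**Step 3**
Reactants: 3, 3-bromo-2-methyl-5-(prop-1-en-2-yl)furan
Product: 4, trimethyl{[2-methyl-5-(prop-1-en-2-yl)furan-3-yl]oxy}silane
Conditions: t-BuLi (2.05 eq), Et2O, −78 °C; then Me3SiOOSiMe3, −78 → 0 °C
Reagents that add atoms: bis(trimethylsilyl) peroxide, C[Si](C)(C)OO[Si](C)(C)C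
Why: Br/Li exchange gives a 3-furyllithium that cannot isomerise (both α-positions are substituted) and attacks the peroxide O–O bond (electrophilic oxygenation of an aryl/vinyl-lithium), giving the aromatic silyl enol ether directly.

**Step 4 (key step)**
Reactants: 4, trimethyl{[2-methyl-5-(prop-1-en-2-yl)furan-3-yl]oxy}silane
Product: 5, (R)-2-allyl-2-methyl-5-(prop-1-en-2-yl)furan-3(2H)-one
Conditions: Pd2(dba)3 (2.5 mol%), (R)-t-Bu-PHOX (6 mol%), diallyl carbonate (1.05 eq), Bu4N Ph3SiF2 (TBAT, 35 mol%), THF, 25 °C
Reagents that add atoms: diallyl carbonate, C=CCOC(=O)OCC=C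
Why: Proposed new method: fluoride releases the 3-furanolate, which binds the PHOX–Pd(π-allyl) cation through oxygen and undergoes inner-sphere C–C reductive elimination at C2 (the enolate α-carbon; C-allylation is favoured because the furan's aromatic stabilisation is small), breaking aromaticity and setting C10 as R under ligand control; the closest known reaction is the enantioselective Tsuji allylation of silyl enol ethers and allyl enol carbonates, including α-oxygenated tetrasubstituted enolates, and the ligand hand is chosen by analogy with 2-methylcyclohexanone and must be confirmed experimentally.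

**Step 5**
Reactants: 5, (R)-2-allyl-2-methyl-5-(prop-1-en-2-yl)furan-3(2H)-one
Product: 6, (R)-2-[2-methyl-3-oxo-5-(prop-1-en-2-yl)-2,3-dihydrofuran-2-yl]acetaldehyde
Conditions: OsO4 (2 mol%), NaIO4 (4 eq), 2,6-lutidine, dioxane/H2O 3:1, 0 °C → rt; use crude at once
Reagents that add atoms: osmium tetroxide, O=[Os](=O)(=O)=O; sodium periodate, [Na+].[O-]I(=O)(=O)=O
Why: Lemieux–Johnson cleavage should select the isolated monosubstituted allyl alkene because the isopropenyl and ring alkenes belong to an electron-poor cross-conjugated vinylogous ester; C10 is untouched and the aldehyde is kept away from base to avoid retro-oxa-Michael opening.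

**Step 6**
Reactants: 7, (E)-but-2-enal (crotonaldehyde); 8, tert-butyldimethyl(prop-2-yn-1-yloxy)silane
Product: 9, (4R,5E)-1-[(tert-butyldimethylsilyl)oxy]hept-5-en-2-yn-4-ol
Conditions: Me2Zn (3 eq), (S,S)-ProPhenol (10 mol%; enantiomer chosen to give 4R, check by Mosher ester), Ph3PO (20 mol%), toluene, 0 °C
Reagents that add atoms: none
Why: Dinuclear Zn–ProPhenol asymmetric alkynylation of an enal, a good substrate class for this catalyst, sets the future C6 stereocentre under catalyst control.

**Step 7**
Reactants: 9, (4R,5E)-1-[(tert-butyldimethylsilyl)oxy]hept-5-en-2-yn-4-ol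
Product: 10, (2Z,4R,5E)-1-[(tert-butyldimethylsilyl)oxy]-2-iodohepta-2,5-dien-4-ol
Conditions: Red-Al (1.5 eq), THF, 0 °C → rt; EtOAc; then I2, −78 → 0 °C
Reagents that add atoms: iodine, II
Why: Hydroxyl-directed trans-hydroalumination puts Al on the alkyne carbon distal to the carbinol, and iodinolysis with retention gives the vinyl iodide with I cis to the carbinol carbon, which fixes the butenolide geometry without touching C6.

**Step 8**
Reactants: 10, (2Z,4R,5E)-1-[(tert-butyldimethylsilyl)oxy]-2-iodohepta-2,5-dien-4-ol
Product: 11, (R)-3-{[(tert-butyldimethylsilyl)oxy]methyl}-5-[(E)-prop-1-en-1-yl]furan-2(5H)-one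
Conditions: MeLi (1.0 eq), then t-BuLi (2.1 eq), THF, −78 °C; CO2; then aq. NaHSO4, 0 °C → rt
Reagents that add atoms: carbon dioxide, O=C=O
Why: I/Li exchange on the lithium alkoxide and carboxylation give a (Z)-γ-hydroxy acid that lactonises on acidification; no Pd(0) is used, so the doubly allylic C6–O bond cannot ionise and racemise.

**Step 9**
Reactants: 11, (R)-3-{[(tert-butyldimethylsilyl)oxy]methyl}-5-[(E)-prop-1-en-1-yl]furan-2(5H)-one
Product: 12, (R)-3-(bromomethyl)-5-[(E)-prop-1-en-1-yl]furan-2(5H)-one
Conditions: Ph3P·Br2 (1.3 eq), CH2Cl2, 0 °C → rt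
Reagents that add atoms: triphenylphosphine dibromide, BrP(Br)(c1ccccc1)(c1ccccc1)c1ccccc1
Why: Direct conversion of a primary allylic silyl ether to the bromide via an oxyphosphonium/SN2 pathway under non-basic conditions, so the base-labile γ-H of the butenolide (C6) is not epimerised.

**Step 10**
Reactants: 6, (R)-2-[2-methyl-3-oxo-5-(prop-1-en-2-yl)-2,3-dihydrofuran-2-yl]acetaldehyde; 12, (R)-3-(bromomethyl)-5-[(E)-prop-1-en-1-yl]furan-2(5H)-one
Product: 13, (R)-2-{(S)-2-hydroxy-2-[(2R,3R)-4-methylene-5-oxo-2-((E)-prop-1-en-1-yl)tetrahydrofuran-3-yl]ethyl}-2-methyl-5-(prop-1-en-2-yl)furan-3(2H)-one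
Conditions: Zn dust (3 eq), THF/sat. aq. NH4Cl 4:1, 0 °C → rt
Reagents that add atoms: none (all atoms from 6 and 12)
Why: Zn-Barbier allylation (SE2′) in which the allylzinc adds through C7 on the face anti to the C6 propenyl group (6,7-trans, 7R) via a chair Zimmerman–Traxler transition state with the ring γ-substituent and the aldehyde chain equatorial (7,8-anti, 8S), forming the exo-methylene lactone and reacting only at the aldehyde.

**Step 11**
Reactants: 13, the Barbier alcohol above; 14, angelic acid [(Z)-2-methylbut-2-enoic acid]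
Product: 15, (S)-1-[(2R,3R)-4-methylene-5-oxo-2-((E)-prop-1-en-1-yl)tetrahydrofuran-3-yl]-2-[(R)-2-methyl-3-oxo-5-(prop-1-en-2-yl)-2,3-dihydrofuran-2-yl]ethyl (Z)-2-methylbut-2-enoate
Conditions: 14, 2,4,6-trichlorobenzoyl chloride, Et3N, toluene, rt; then 13, 75 °C (no DMAP)
Reagents that add atoms: none (acyl group from 14)
Why: Yamaguchi-type mixed-anhydride esterification without DMAP acylates C8-OH with retention and without angelate → tiglate isomerisation, and capping the hydroxyl prevents 6,12 → 8,12 translactonisation.

**Step 12**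
Reactants: 15, the angelate triene above
Product: 16, lychnopholide
Conditions: Hoveyda–Grubbs II (15 mol%), 1,4-benzoquinone (30 mol%), toluene (1 mM), 90 °C
Reagents that add atoms: none (propene is lost)
Why: Ring-closing metathesis initiates at the propenyl group and closes onto the isopropenyl group, and the furanone-bridged nine-membered ring can only hold the cis (Z) C4=C5 alkene, while the angelate and the exo-methylene lactone are poor metathesis partners.

## Compound list

1 | 2-acetyl-5-methylfuran | CC(=O)c1ccc(C)o1 | starting material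
2 | 1-(4-bromo-5-methylfuran-2-yl)ethan-1-one | CC(=O)c1cc(Br)c(C)o1 | intermediate
3 | 3-bromo-2-methyl-5-(prop-1-en-2-yl)furan | C=C(C)c1cc(Br)c(C)o1 | intermediate
4 | trimethyl{[2-methyl-5-(prop-1-en-2-yl)furan-3-yl]oxy}silane | C=C(C)c1cc(O[Si](C)(C)C)c(C)o1 | intermediate
5 | (R)-2-allyl-2-methyl-5-(prop-1-en-2-yl)furan-3(2H)-one | C=C(C)C1=CC(=O)[C@@](C)(CC=C)O1 | intermediate
6 | (R)-2-[2-methyl-3-oxo-5-(prop-1-en-2-yl)-2,3-dihydrofuran-2-yl]acetaldehyde | C=C(C)C1=CC(=O)[C@@](C)(CC=O)O1 | intermediate
7 | (E)-but-2-enal | C/C=C/C=O | starting material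
8 | tert-butyldimethyl(prop-2-yn-1-yloxy)silane | C#CCO[Si](C)(C)C(C)(C)C | starting material
9 | (4R,5E)-1-[(tert-butyldimethylsilyl)oxy]hept-5-en-2-yn-4-ol | C/C=C/[C@@H](O)C#CCO[Si](C)(C)C(C)(C)C | intermediate
10 | (2Z,4R,5E)-1-[(tert-butyldimethylsilyl)oxy]-2-iodohepta-2,5-dien-4-ol | C/C=C/[C@@H](O)/C=C(\I)CO[Si](C)(C)C(C)(C)C | intermediate
11 | (R)-3-{[(tert-butyldimethylsilyl)oxy]methyl}-5-[(E)-prop-1-en-1-yl]furan-2(5H)-one | C/C=C/[C@H]1OC(=O)C(CO[Si](C)(C)C(C)(C)C)=C1 | intermediate
12 | (R)-3-(bromomethyl)-5-[(E)-prop-1-en-1-yl]furan-2(5H)-one | C/C=C/[C@H]1OC(=O)C(CBr)=C1 | intermediate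
13 | (R)-2-{(S)-2-hydroxy-2-[(2R,3R)-4-methylene-5-oxo-2-((E)-prop-1-en-1-yl)tetrahydrofuran-3-yl]ethyl}-2-methyl-5-(prop-1-en-2-yl)furan-3(2H)-one | C=C(C)C1=CC(=O)[C@@](C)(C[C@H](O)[C@@H]2[C@@H](/C=C/C)OC(=O)C2=C)O1 | intermediate
14 | angelic acid | C/C=C(/C)C(=O)O | starting material
15 | C8 angelate of 13 | C=C(C)C1=CC(=O)[C@@](C)(C[C@H](OC(=O)/C(C)=C\C)[C@@H]2[C@@H](/C=C/C)OC(=O)C2=C)O1 | intermediate
16 | lychnopholide | C=C1C(=O)O[C@@H]2/C=C(/C)C3=CC(=O)[C@@](C)(C[C@H](OC(=O)/C(C)=C\C)[C@@H]12)O3 | target

## Summary

Total steps: 12. Longest linear sequence: 8 (steps 1–5, 10, 11, 12).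

Three steps most likely to fail, each with a fallback:

1. **Step 12 (RCM).** Closing a strained ten-membered carbocycle through a trisubstituted, conjugated alkene may stall or give oligomers. Fallback: change the ring-closing bond. Make the Z-C4=C5 alkene intermolecularly at the aromatic stage (Negishi coupling of a 5-furylzinc with a (Z)-3-iodobut-2-enyl unit carrying the butenolide), then close the macrocycle by an intramolecular Zn/Cr Barbier allylation at C7–C8.

2. **Step 4 (dearomative asymmetric allylation).** O-allylation, C4-allylation or low ee are possible. Fallback: Cu-catalysed etherification of 3 with allyl alcohol and thermal dearomative Claisen rearrangement give racemic 5. Carry it forward and separate the two diastereomers of 13 formed with enantiopure 12, so the butenolide resolves C10.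

3. **Step 5 (selective alkene cleavage and labile aldehyde).** The isopropenyl group may be over-oxidised, or the aldehyde may undergo β-elimination. Fallback: treat 2 with MeMgBr instead of the Wittig reagent and carry C4 as a TES-protected tertiary carbinol through steps 3–5, 10 and 11. Reveal the isopropenyl group by Burgess dehydration just before the RCM, so that no second alkene is present during the cleavage.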